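I could not read the effect of coupling partner from the earlier runs, since ash and birch both held it at 0.60 equiv.

common to all: starting material 0.30 M

|  | coupling partner | free catalyst | remark | time |
|---|---|---|---|---|
| ash | 0.60 equiv | 1.3 mol% | run made earlier |  |
| birch | 0.60 equiv | 4 mol% | run made earlier |  |
| beta | 0.600 equiv | 2 mol% |  | 8.0 min |
| epsilon | 2.00 equiv | 2 mol% |  | 8.0 min |
| delta | 6.00 equiv | 2 mol% |  | 8.0 min |

- ash (time / min: target / %): 0.250: 3; 0.667: 5; 1.33: 1; 2.00: 5; 3.00: 8
- birch (time / min: target / %): 0.500: 3; 1.00: 7; 1.50: 9; 2.50: 21; 3.00: 20

(scatter of a reading: 2 percentage points)

- target is meant together with its crystals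
- solid, in amounts per volume of the solution: crystals
- what may be going on: coupling partner + free catalyst <-> catalyst intermediate A; crystals <-> target; starting material + catalyst intermediate A <-> catalyst intermediate B; catalyst intermediate B <-> free catalyst + target
- "hardly changes" means that all values lie within two and a half points (for a concentration: within two and a half percent of the largest)

1. amount of target at the end, in percent of the starting material charged for beta, epsilon, delta, in this order
2. how that number moves from the first to the last of them (falls all the way / rises all the way / falls, then rises / hardly changes / rises, then falls)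

What ash and birch did show was the effect of catalyst. At the same 3.00 min, time drops out of a ratio. Birch's reading of target stood 2.50 times ash's, on 3.08 times the loading, so within the scatter target went roughly with catalyst.

I therefore divided target by loading and time. Birch gave 1.67 min⁻¹ for this turnover rate, the turnover frequency: target made per catalyst per minute, averaged over the run. Ash gave 2.05 min⁻¹. Each reading carries 2 percentage points, on 8% in ash and 20% in birch, so I took birch.

At 2 mol% over 8.0 min, my turnover rate gave 26.7% for beta. Epsilon and delta have the same loading and time, so I set the same figure against them and read any gap as the work of the extra partner.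

The forecast said 26%, 31% and 34%, rises all the way, on the ground that “More partner should remove that slowing and saturate the catalyst further”.

The flasks gave 23.1%, 54.8% and 82.0%, which rises all the way.

    coupling partner + free catalyst ⇌ catalyst intermediate A (K = 0.660 M⁻¹, k = 2.00 M⁻¹ s⁻¹)
    crystals ⇌ target, rate k2*(cs2 - [target]) while solid is left; crystals form when [target] > cs2 (solubility = 0.0860 M, k = 0.0880 s⁻¹)
    starting material + catalyst intermediate A ⇌ catalyst intermediate B (K = 4.20 M⁻¹, k = 1.50 M⁻¹ s⁻¹)
    catalyst intermediate B ⇌ free catalyst + target (K = 9.90 M, k = 1.90 s⁻¹)

Beta's 23.1% means a turnover rate of 1.44 min⁻¹ on average over 8.0 min, less than the 1.67 min⁻¹ I read from birch over 3.00 min. At 8.00 min, free catalyst, the resting state in beta, held 92.3% of the catalyst charged. Delta's 82.0% means 5.13 min⁻¹ on average, 3.56 times beta's, on ten times the partner. At 8.00 min, catalyst intermediate A held 49.0% of the catalyst in delta, against 6.18% in beta.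

The numbers in the tables were generated by integration for substances that don't exist; noise was put on by code.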